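in all of them: starting complex 0.80 M

| flask | incoming ligand | remark | time |
|---|---|---|---|
| red | 1.1 M | run made earlier |  |
| ochre | 1.8 M | run made earlier |  |
| flask | 0.800 M |  | 30 h |

| run | time / h | complex with one exchanged / % | starting complex / % |
|---|---|---|---|
| red | 0.500 | 16.0 | 79.8 |
| red | 1.33 | 26.2 | 54.6 |
| red | 2.50 | 26.7 | 33.8 |
| red | 5.00 | 19.9 | 13.2 |
| red | 12.0 | 12.8 | 1.5 |
| red | 25.0 | 12.7 | 0.1 |
| ochre | 0.500 | 24.2 | 68.7 |
| ochre | 1.33 | 34.4 | 37.7 |
| ochre | 2.50 | 30.8 | 16.5 |
| ochre | 5.00 | 21.1 | 3.5 |
| ochre | 12.0 | 14.8 | 0 |
| ochre | 25.0 | 13.0 | 0.1 |

(each reading ± 0.3 percentage points)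

* time, not beyond 30 h, at which the flask holds most complex with one exchanged
* the amount of complex with one exchanged, in percent of the starting complex charged, at that time
* earliest time at which at least nineteen twentieths of that best amount are there
* latest time at which they still are

1. We reckon with a ratio: how fast starting complex feeds complex with one exchanged, over how fast that complex drains away. Its peak comes where feed and drain match.

2. Between the first and third readings, the decay constant of starting complex divided by the ligand charge gives 0.390 /M/h in the red run and 0.396 /M/h in the ochre run. So c(incoming ligand) sets the pace, pseudo-first-order while it holds.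

3. From 1.33 h to 2.50 h the red run's complex with one exchanged barely moves, so we take feed equal to drain there, which gives a drain constant of 0.718 /h.

4. The feed-to-drain ratio r is 0.435 for the flask: the rate constant times c(incoming ligand) over the drain constant. For two first-order steps, the peak share is r to the power one over (one minus r).

5. Extreme one: c(incoming ligand) stays at its charge, and the flask peaks at 22.9 % after 2.05 h. Extreme two: the pace falls one for one with starting complex, leaving 0.487 M by then, so r is 0.265 and the peak 16.4 %.

6. Late in the red run the decay constant reads 0.311 /h, more than the 0.158 /h of one-for-one loss. That reading is of starting complex, not of incoming ligand, so we place the flask's peak somewhere between 16.4 % and 22.9 %.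

7. The forecast says 21.5 % at 2.3 h, below our extreme one, with the window from 1.45 h to 3.5 h; its words are that “the rate sags only mildly late on”.

8. The flask gives 22.5 % at 2.17 h, with the window from 1.46 h to 3.21 h, within the forecast's margins.

    starting complex + incoming ligand ⇌ leaving ligand + complex with one exchanged (K = 22.0, k = 0.418 /M/h)
    complex with one exchanged + incoming ligand ⇌ leaving ligand + complex with two exchanged (K = 0.220, k = 0.166 /M/h)
    complex with one exchanged ⇌ isomer of the product (K = 4.50, k = 0.432 /h)
    leaving ligand + starting complex → side product (k = 0.412 /M/h)

Our drain is one number, but in the flask complex with one exchanged has two ways on: at 30.0 h, counting forward rates, it goes to isomer of the product 10 times as fast as to complex with two exchanged. At that time the flask holds 51.8 % of isomer of the product against 2.39 % of complex with two exchanged. For the neighbour flask charged with 2.0 M of incoming ligand, r becomes 1.09, which reckons a peak of 38.4 %; that flask gives 35.7 %.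

All runs stem from a simulated flask for an exercise; the scatter is artificial.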